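At late times the south and east runs stand far apart. At 3.00 h the south run holds 36% left-handed product and 52% right-handed product, the east run 14% and 38%, yet their recipes differ just in impurity, 0.10 mM against 0.40 mM.

common to all: left-handed substrate 0.25 M; right-handed substrate 0.25 M; added ligand 0.25 mM

| run | partner | free catalyst | impurity | remark | time |
|---|---|---|---|---|---|
| south | 2 equiv | 0.2 mol% | 0.10 mM | run made earlier |  |
| east | 2 equiv | 0.2 mol% | 0.40 mM | run made earlier |  |
| west | 2 equiv | 0.1 mol% | 0.20 mM | run made earlier |  |
| flask | 2.00 equiv | 0.2 mol% | 0.20 mM |  | 3.0 h |

| run | time / h | left-handed product / % | right-handed product / % | left-handed substrate / % |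
|---|---|---|---|---|
| south | 0.250 | 6 | 22 | 45 |
| south | 0.333 | 10 | 24 | 43 |
| south | 0.500 | 9 | 35 | 39 |
| south | 0.833 | 14 | 46 | 34 |
| south | 1.33 | 18 | 52 | 26 |
| south | 2.00 | 31 | 51 | 22 |
| south | 3.00 | 36 | 52 | 13 |
| east | 0.417 | 0 | 14 | 52 |
| east | 0.833 | 3 | 14 | 47 |
| east | 1.33 | 6 | 27 | 44 |
| east | 1.50 | 10 | 28 | 46 |
| east | 2.00 | 13 | 32 | 44 |
| east | 2.50 | 16 | 37 | 41 |
| east | 3.00 | 14 | 38 | 36 |
| west | 0.250 | 5 | 1 | 48 |
| west | 0.833 | 3 | 8 | 45 |
| west | 1.33 | 3 | 16 | 44 |
| west | 2.00 | 1 | 19 | 47 |
| west | 3.00 | 10 | 23 | 42 |

(scatter of a reading: 2 percentage points)

1. excess of left-handed product over right-handed product in the product at 4.0 min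
2. excess of left-handed product over right-handed product in the product at 3.0 h
3. part of the left-handed substrate and right-handed substrate charged together that has reacted at 3.0 h

- free catalyst is single-handed; left-handed substrate and right-handed substrate are mirror images of each other, charged as a racemate, each of them at the stated concentration
- the analysis behind the earlier runs scatters by 2 percentage points, standard deviation
- on the list of suspects stand: free catalyst + right-handed substrate <-> catalyst intermediate B; free catalyst + left-handed substrate <-> catalyst intermediate A; partner -> decomposition product; partner + catalyst intermediate B -> free catalyst + right-handed product; free catalyst + added ligand <-> idle complex; free catalyst + impurity -> spent catalyst; partner + catalyst intermediate A -> free catalyst + left-handed product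
- an excess is below zero if the other one leads

The quantity to watch is the poisoned share, 40.0% in the flask: impurity charged over free catalyst charged, the part of the catalyst lost if each impurity removes one free catalyst for good, the rest, in whatever form it stands, being working catalyst. This poisoning has impurity as its limiting reagent in these runs. The share is 20.0% in the south run and 80.0% in the east run, leaving 0.400 mM and 0.100 mM of working catalyst. The east run has a quarter of the south run's working catalyst, so, if the rate goes with working catalyst at otherwise equal charges, its 3.00 h should match the south run at 0.750 h. Its final readings lie at or between the south readings at 0.500 h and 0.833 h.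

By this reckoning the flask keeps 0.300 mM, so its 3.0 h corresponds to 2.25 h in the south run, a little past the reading at 2.00 h. At that reading the south run shows products summing to 82.0% and an excess of −24.4%, and this reckoning commits to about those values for the flask at 3.0 h. The forecast gives an excess of −68% at 4.0 min, an excess of −23% at 3.0 h and 81% reacted at 3.0 h, its reacted part just below that reading, and states: "The impurity therefore kills catalyst about stoichiometrically".

The flask gives an excess of −63.2% at 4.0 min, an excess of −26.7% at 3.0 h and 77.3% reacted at 3.0 h, each within the tolerance of the forecast.

    free catalyst + right-handed substrate ⇌ catalyst intermediate B (K = 11.1 /M, k = 94.4 /M/s)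
    free catalyst + left-handed substrate ⇌ catalyst intermediate A (K = 0.970 /M, k = 20.6 /M/s)
    partner → decomposition product (k = 1.25 × 10⁻⁶ /s)
    partner + catalyst intermediate B → free catalyst + right-handed product (k = 1.57 /M/s)
    free catalyst + added ligand ⇌ idle complex, settled at all times (K = 9200 /M)
    free catalyst + impurity → spent catalyst (k = 829 /M/s)
    partner + catalyst intermediate A → free catalyst + left-handed product (k = 3.87 /M/s)

By 0.300 h the flask holds impurity at 0% of its own charge and spent catalyst at 40.0% of the catalyst charged, the share 40.0% reckoned from the charges. At 3.00 h the step to right-handed product uses partner at 0.22 of the rate of the step to left-handed product, while right-handed substrate stands at 1.03% against 21.7% of left-handed substrate.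

For the neighbour with 0.08 mol% of free catalyst, the poisoned share comes to 100%, which leaves no working catalyst by this reckoning. Computed, that flask has 99.7% spent catalyst and 3.21% reacted at 3.00 h.

(The data were generated by integration on assumed constants, and the scatter is random.)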